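**Retrosynthetic overview**

1. Target 16 ⇐ acid unmasking of the tris-MOM/TES chalcone 15 ⇐ C5–acyl bond: lithiation of dihydrobenzofuran 8 between its two OMOM groups and 1,2-addition to cinnamoyl Weinreb amide 12 (ring B and the E-enone arrive preformed; 12 by Horner–Wadsworth–Emmons reaction of 9 with 10).
2. 8 ⇐ one-operation palladium/norbornene [3+2] annulation of aryl iodide 2 (ring A, from 5-iodoresorcinol 1) with (S)-epoxide 6: first C3–C3a (ortho C–H alkylation), then O1–C7a (aryl C–O reductive elimination), which closes the dihydrofuran ring (ring C).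
3. Enabling feature (benzofuran numbering): O1–C7a and C3–C3a lie on adjacent carbons of ring A (an ipso/ortho pair). C7a is meta to both C4–O and C6–O, so it maps onto the iodide of 5-iodoresorcinol, whose two ortho C–H bonds are equivalent. The stereocentre C2 bears O1, so an epoxide delivers it without its C2–O bond ever being broken.
4. 6 ⇐ hydrolytic kinetic resolution of racemic epoxide 5 ⇐ silylation and epoxidation of 2-methylbut-3-en-2-ol 3.
5. Ring order: rings A and B are bought; ring C is the only ring formed (step 5).

Key step: step 5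

Assumption: the (R,R)-cobalt salen catalyst is taken to leave the (S)-epoxide, as for epichlorohydrin- and glycidate-type epoxides whose substituent outranks the ring CH2 (otherwise the (S,S) catalyst is used); 1, 9, 10 and the cobalt salen complex are taken as commercial.

**Route**

Step 1
Reactants: 1 5-iodobenzene-1,3-diol
Product: 2 1-iodo-3,5-bis(methoxymethoxy)benzene
Conditions: MOMCl (2.5 equiv), iPr2NEt, CH2Cl2, 0 °C to rt
Reagents that add atoms: chloromethyl methyl ether (MOMCl), COCCl
Why: Williamson-type O-alkylation of both phenols gives the mirror-symmetric bis-MOM ether, whose acetal groups survive base and organometallics and later direct the lithiation.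

Step 2
Reactants: 3 2-methylbut-3-en-2-ol
Product: 4 triethyl[(2-methylbut-3-en-2-yl)oxy]silane
Conditions: TESOTf, 2,6-lutidine, CH2Cl2, 0 °C
Reagents that add atoms: triethylsilyl trifluoromethanesulfonate (TESOTf), CC[Si](CC)(CC)OS(=O)(=O)C(F)(F)F
Why: Silylation of a tertiary alcohol with a silyl triflate and a hindered pyridine base; the TES ether blocks Payne rearrangement and any ring closure through the tertiary oxygen later on.

Step 3
Reactants: 4 triethyl[(2-methylbut-3-en-2-yl)oxy]silane
Product: 5 rac-triethyl{[2-(oxiran-2-yl)propan-2-yl]oxy}silane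
Conditions: mCPBA (1.5 equiv), NaHCO3, CH2Cl2, 0 °C to rt
Reagents that add atoms: meta-chloroperbenzoic acid (mCPBA), O=C(OO)c1cccc(Cl)c1
Why: Prilezhaev epoxidation of the terminal alkene under buffered conditions that spare the silyl ether; the new stereocentre is formed without facial bias (racemate) and is resolved in step 4.

Step 4
Reactants: 5 rac-triethyl{[2-(oxiran-2-yl)propan-2-yl]oxy}silane
Product: 6 (S)-triethyl{[2-(oxiran-2-yl)propan-2-yl]oxy}silane
Conditions: (R,R)-(salen)Co(OAc) (1–2 mol%), H2O (0.55 equiv), THF (minimal), 0 °C to rt; distillation or chromatography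
Reagents that add atoms: none
Why: Jacobsen hydrolytic kinetic resolution: the trivalent cobalt complex (R,R)-N,N'-bis(3,5-di-tert-butylsalicylidene)-1,2-cyclohexanediaminocobalt acetate should deliver water to the CH2 terminus of the (R)-epoxide only, leaving the (S)-epoxide that carries the single stereocentre of the target.

Step 5
Reactants: 2 1-iodo-3,5-bis(methoxymethoxy)benzene; 6 (S)-triethyl{[2-(oxiran-2-yl)propan-2-yl]oxy}silane
Product: 8 (S)-4,6-bis(methoxymethoxy)-2-[2-(triethylsilyloxy)propan-2-yl]-2,3-dihydro-1-benzofuran, via six-membered aryl(alkoxo)palladium chelate 7 (not isolated)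
Conditions: Pd(OAc)2 (10 mol%), RuPhos (20 mol%), 1-methylnorbornene (bridgehead-substituted mediator, 50 mol%), Cs2CO3 (2.5 equiv), 1,4-dioxane, 110 °C
Reagents that add atoms: none
Why: Proposed new method: zerovalent palladium adds to the C–I bond of 2, the norbornene inserts and relays the metal to an ortho C–H bond (the two are identical by the mirror symmetry of 2), and the resulting aryl-norbornyl palladacycle of divalent palladium opens epoxide 6 at its CH2 terminus (oxidative addition to tetravalent palladium, then C–C reductive elimination), which makes the C3–C3a bond. β-Carbon elimination then expels the norbornene and leaves the six-membered aryl(alkoxo)palladium chelate 7, whose C(sp2)–O reductive elimination forms the O1–C7a bond and so closes the five-membered dihydrofuran ring (ring C) by contraction of the palladacycle, returning zerovalent palladium. The closest known reaction type is the Catellani-type palladium/norbornene [3+2] annulation of ortho-substituted aryl iodides with epoxides to 2,3-dihydrobenzofurans; what is new is an aryl iodide with two free ortho positions, for which a bridgehead-substituted norbornene (known to stop ortho aminations and acylations after one event) together with the chelating tethered alkoxide should make norbornene extrusion faster than a second C–H palladation. No stereocentre is formed: C2 comes from 6 with its C–O bond untouched, so the (S) configuration is carried over as such. The step needs terminal opening of the epoxide (secured by the fully substituted carbon next to the other terminus), closure through the secondary oxygen only (the tertiary one is silylated) and reductive elimination faster than β-hydride loss from the alkoxide (favoured by the five-membered ring being formed and by the bulky biaryl phosphine).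

Step 6
Reactants: 9 4-(methoxymethoxy)benzaldehyde; 10 diethyl {2-[methoxy(methyl)amino]-2-oxoethyl}phosphonate
Product: 12 (E)-N-methoxy-3-[4-(methoxymethoxy)phenyl]-N-methylprop-2-enamide, via sodium phosphonate carbanion 11 (not isolated)
Conditions: NaH, THF, 0 °C; then 9, 0 °C to rt
Reagents that add atoms: none
Why: Horner–Wadsworth–Emmons olefination with an amide-stabilised phosphonate, which should give the E-alkene under thermodynamic control.

Step 7
Reactants: 8 (S)-4,6-bis(methoxymethoxy)-2-[2-(triethylsilyloxy)propan-2-yl]-2,3-dihydro-1-benzofuran; 12 (E)-N-methoxy-3-[4-(methoxymethoxy)phenyl]-N-methylprop-2-enamide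
Product: 15 (S,E)-1-{4,6-bis(methoxymethoxy)-2-[2-(triethylsilyloxy)propan-2-yl]-2,3-dihydro-1-benzofuran-5-yl}-3-[4-(methoxymethoxy)phenyl]prop-2-en-1-one, via C5 aryllithium 13 (not isolated), via lithium N,O-hemiaminal adduct 14 (not isolated)
Conditions: n-BuLi (1.2 equiv), THF, 0 °C; then 12, −78 °C to 0 °C; then H2O
Reagents that add atoms: none
Why: Directed ortho-metalation at C5, the only C–H flanked by two chelating OMOM groups, followed by a Weinreb ketone synthesis (1,2-addition to the non-enolisable enamide, the chelated adduct preventing over-addition) installs the chalcone with its E-alkene intact and leaves C2 untouched.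

Step 8
Reactants: 15 (S,E)-1-{4,6-bis(methoxymethoxy)-2-[2-(triethylsilyloxy)propan-2-yl]-2,3-dihydro-1-benzofuran-5-yl}-3-[4-(methoxymethoxy)phenyl]prop-2-en-1-one
Product: 16 (S,E)-1-[4,6-dihydroxy-2-(2-hydroxypropan-2-yl)-2,3-dihydro-1-benzofuran-5-yl]-3-(4-hydroxyphenyl)prop-2-en-1-one
Conditions: HCl (3 M aq., catalytic to 2 equiv), MeOH, rt to 40 °C, monitored and stopped at full conversion
Reagents that add atoms: none
Why: Acid-catalysed acetal exchange with methanol should remove the three MOM ethers (the two next to the carbonyl with chelation assistance) and methanolyse the tertiary TES ether in the same operation, under conditions of the kind used for related 2',6'-dihydroxychalcones.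

**Compound list**

1 | 5-iodobenzene-1,3-diol (5-iodoresorcinol) | Oc1cc(O)cc(I)c1 | starting material
2 | 1-iodo-3,5-bis(methoxymethoxy)benzene | COCOc1cc(I)cc(OCOC)c1 | intermediate
3 | 2-methylbut-3-en-2-ol | CC(C)(O)C=C | starting material
4 | triethyl[(2-methylbut-3-en-2-yl)oxy]silane | CC[Si](CC)(CC)OC(C)(C)C=C | intermediate
5 | rac-triethyl{[2-(oxiran-2-yl)propan-2-yl]oxy}silane | CC[Si](CC)(CC)OC(C)(C)C1CO1 | intermediate
6 | (S)-triethyl{[2-(oxiran-2-yl)propan-2-yl]oxy}silane | CC[Si](CC)(CC)OC(C)(C)[C@@H]1CO1 | intermediate
7 | six-membered aryl(alkoxo)palladium chelate of divalent palladium (phosphine ligand omitted) | CC[Si](CC)(CC)OC(C)(C)[C@@H]1Cc2c(OCOC)cc(OCOC)cc2[Pd]O1 | intermediate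
8 | (S)-4,6-bis(methoxymethoxy)-2-[2-(triethylsilyloxy)propan-2-yl]-2,3-dihydro-1-benzofuran | CC[Si](CC)(CC)OC(C)(C)[C@@H]1Cc2c(OCOC)cc(OCOC)cc2O1 | intermediate
9 | 4-(methoxymethoxy)benzaldehyde | COCOc1ccc(C=O)cc1 | starting material
10 | diethyl {2-[methoxy(methyl)amino]-2-oxoethyl}phosphonate | CCOP(=O)(CC(=O)N(C)OC)OCC | starting material
11 | sodium salt of the α-carbanion of 10 | CCOP(=O)([CH-]C(=O)N(C)OC)OCC.[Na+] | intermediate
12 | (E)-N-methoxy-3-[4-(methoxymethoxy)phenyl]-N-methylprop-2-enamide | CON(C)C(=O)/C=C/c1ccc(OCOC)cc1 | intermediate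
13 | {(S)-4,6-bis(methoxymethoxy)-2-[2-(triethylsilyloxy)propan-2-yl]-2,3-dihydro-1-benzofuran-5-yl}lithium | CC[Si](CC)(CC)OC(C)(C)[C@@H]1Cc2c(OCOC)c([Li])c(OCOC)cc2O1 | intermediate
14 | lithium alkoxide of the tetrahedral adduct of 13 and 12 (carbinol centre unassigned) | CC[Si](CC)(CC)OC(C)(C)[C@@H]1Cc2c(OCOC)c(C(O[Li])(/C=C/c3ccc(OCOC)cc3)N(C)OC)c(OCOC)cc2O1 | intermediate
15 | (S,E)-1-{4,6-bis(methoxymethoxy)-2-[2-(triethylsilyloxy)propan-2-yl]-2,3-dihydro-1-benzofuran-5-yl}-3-[4-(methoxymethoxy)phenyl]prop-2-en-1-one | CC[Si](CC)(CC)OC(C)(C)[C@@H]1Cc2c(OCOC)c(C(=O)/C=C/c3ccc(OCOC)cc3)c(OCOC)cc2O1 | intermediate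
16 | (S,E)-1-[4,6-dihydroxy-2-(2-hydroxypropan-2-yl)-2,3-dihydro-1-benzofuran-5-yl]-3-(4-hydroxyphenyl)prop-2-en-1-one | CC(C)(O)[C@@H]1Cc2c(cc(O)c(C(=O)/C=C/c3ccc(O)cc3)c2O)O1 | target

**Step count**

Total: 8 steps. Longest linear sequence: 6 steps (steps 2, 3, 4, 5, 7, 8).

**Steps most likely to fail, with fallbacks**

Step 5 (proposed new method). The relay may not stop after one ortho event (a second C–H palladation before norbornene extrusion, leading to double alkylation), palladation next to an OMOM group may be slow, or the secondary palladium alkoxide may lose a β-hydride instead of closing the ring. The fallback makes the two bonds one after the other with known chemistry, setting out from 2 and 6 and returning at 8. Electrophilic iodination of 2 (NIS, MeCN, rt) should occur para to one OMOM group and next to the iodine, giving 1,2-diiodo-3,5-bis(methoxymethoxy)benzene F1. Iodine–magnesium exchange (iPrMgCl·LiCl, THF, −40 °C) should take the iodine flanked by OMOM (chelation and inductive assistance), giving [2-iodo-4,6-bis(methoxymethoxy)phenyl]magnesium chloride F2. Kept cold to avoid aryne formation, F2 opens 6 at CH2 under CuI catalysis (10 mol%, −40 to 0 °C) to (S)-1-[2-iodo-4,6-bis(methoxymethoxy)phenyl]-3-methyl-3-(triethylsilyloxy)butan-2-ol F3. An intramolecular Ullmann-type etherification (CuI, 1,10-phenanthroline, Cs2CO3, toluene, 110 °C) then forms the same O1–C7a bond and gives 8.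

Step 7. Lithiation may partition between C5 and C7 (the latter flanked by OMOM and the ring oxygen), and the hindered aryllithium may add sluggishly or in conjugate fashion to the enamide, or fragment its N-methoxy group. The fallback sets out from 8 and returns at 15, building the enone by condensation and not by acyl transfer. The aryllithium 13 is added inversely to acetic anhydride (THF, −78 °C) to give 1-{(S)-4,6-bis(methoxymethoxy)-2-[2-(triethylsilyloxy)propan-2-yl]-2,3-dihydro-1-benzofuran-5-yl}ethan-1-one F4, at which stage any regioisomer can be removed. A Claisen–Schmidt condensation of F4 with 9 (KOH, EtOH/H2O, rt) then forms the E-enone and gives 15.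

Step 8. Under protic acid the liberated 2',6'-dihydroxychalcone may close by oxa-Michael addition to flavanones while the slower ring-B acetal is still being cleaved, and the tertiary carbinol may ionise. The fallback sets out from 15 and returns at 16, unmasking in two aprotic stages. Fluoride (tetrabutylammonium fluoride, THF, 0 °C) removes the silyl ether while all phenols are still capped, giving (S,E)-1-[2-(2-hydroxypropan-2-yl)-4,6-bis(methoxymethoxy)-2,3-dihydro-1-benzofuran-5-yl]-3-[4-(methoxymethoxy)phenyl]prop-2-en-1-one F5. Trimethylsilyl triflate with 2,2'-bipyridyl (MeCN, 0 °C) then converts the aryl MOM ethers (and the free carbinol) into trimethylsilyl ethers, giving (S,E)-3-[4-(trimethylsilyloxy)phenyl]-1-{4,6-bis(trimethylsilyloxy)-2-[2-(trimethylsilyloxy)propan-2-yl]-2,3-dihydro-1-benzofuran-5-yl}prop-2-en-1-one F6, which is hydrolysed on work-up with water (citrate buffer) to 16.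

**Further compounds**

F1 | step 5 | 1,2-diiodo-3,5-bis(methoxymethoxy)benzene | COCOc1cc(I)c(I)c(OCOC)c1
F2 | step 5 | [2-iodo-4,6-bis(methoxymethoxy)phenyl]magnesium chloride | COCOc1cc(I)c([Mg]Cl)c(OCOC)c1
F3 | step 5 | (S)-1-[2-iodo-4,6-bis(methoxymethoxy)phenyl]-3-methyl-3-(triethylsilyloxy)butan-2-ol | CC[Si](CC)(CC)OC(C)(C)[C@@H](O)Cc1c(I)cc(OCOC)cc1OCOC
F4 | step 7 | 1-{(S)-4,6-bis(methoxymethoxy)-2-[2-(triethylsilyloxy)propan-2-yl]-2,3-dihydro-1-benzofuran-5-yl}ethan-1-one | CC[Si](CC)(CC)OC(C)(C)[C@@H]1Cc2c(OCOC)c(C(C)=O)c(OCOC)cc2O1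
F5 | step 8 | (S,E)-1-[2-(2-hydroxypropan-2-yl)-4,6-bis(methoxymethoxy)-2,3-dihydro-1-benzofuran-5-yl]-3-[4-(methoxymethoxy)phenyl]prop-2-en-1-one | CC(C)(O)[C@@H]1Cc2c(OCOC)c(C(=O)/C=C/c3ccc(OCOC)cc3)c(OCOC)cc2O1
F6 | step 8 | (S,E)-3-[4-(trimethylsilyloxy)phenyl]-1-{4,6-bis(trimethylsilyloxy)-2-[2-(trimethylsilyloxy)propan-2-yl]-2,3-dihydro-1-benzofuran-5-yl}prop-2-en-1-one | C[Si](C)(C)OC(C)(C)[C@@H]1Cc2c(O[Si](C)(C)C)c(C(=O)/C=C/c3ccc(O[Si](C)(C)C)cc3)c(O[Si](C)(C)C)cc2O1
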